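**Retrosynthetic overview**

1. The target is an oxyresveratrol unit B (C7b, C8b, central ring C9b–C14b, 2,4-dioxyphenyl ring) flanked by two resveratrol units A and C. It contains dihydrofuran A (O11b–C7a–C8a–C10b), the seven-membered ring (C8a–C9a–C10a–C7b–C8b–C9b–C10b) and dihydrofuran C (O13b–C7c–C8c–C14b). The two dihydrofurans are pseudo-enantiomeric (7aS,8aS against 7cR,8cR), so dihydrofuran C needs its own external stereocontrol.
2. Dihydrofuran C is closed last by a [4+1] disconnection of C8c–C7c and C7c–O13b. The partners are the o-quinone methide O13b=C13b–C14b=C8c (C8c bearing the 3,5-dimethoxyphenyl group) of the tetracyclic dimer and a 4-methoxybenzylidene from a twofold-symmetric chiral sulfonium ylide. The enabling feature: C8c is benzylic to the central ring of unit B and ortho to O13b, while the para-oxybenzylic C7c is bonded only to O13b and C8c.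
3. C14b–C8c comes from ortho-specific hydroxyalkylation of the only free phenol (O13b–H) with 3,5-dimethoxybenzaldehyde, then sulfinate exchange to the o-quinone methide precursor.
4. The seven-membered ring comes from acid-mediated 7-endo Friedel–Crafts closure of the C7b cation of a 2,4-dimethoxystilbene onto the resorcinol ring of unit A (C7b set by C8a); the same acid frees O13b–H.
5. Dihydrofuran A comes from a dirhodium-catalysed carbene C–H insertion (C8a into O11b–CH2–aryl). Ring order: dihydrofuran A, seven-membered ring, dihydrofuran C; global demethylation ends the route.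

Key step: step 18

**Remarks**

- Locants follow oligostilbene usage: position 7 of each unit carries the 4-oxyphenyl ring (units A and C) or the 2,4-dioxyphenyl ring (unit B); position 8 carries the 3,5-dioxyphenyl (resorcinol) ring (units A and C; C9a–C14a in unit A) or, for C8b, the central ring of unit B (C9b–C14b).
- Assumption: the 7bS centre (2,4-dioxyphenyl ring on the same face of the seven-membered ring as H-8a) is taken to be the configuration of the ampelopsin B series, which is the one delivered by acid closure of ε-viniferin-type stilbenes.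
- Assumption: Rh2(S-PTAD)4, dirhodium tetrakis[(S)-(1-adamantyl)(N-phthalimido)acetate], is written for the (2R,3S) series in step 7 and the (2R,5R)-thiolanium salt 37 for the (7cR,8cR) series in step 18. Both senses are assigned by analogy. Should a model run show the opposite, the mirror-image catalyst, or the salt made from (2R,5R)-hexane-2,5-diol, is used with nothing else changed.

**Route**

Step 1
Reactants: 1 3,5-dihydroxybenzyl alcohol; 2 4-methoxybenzyl chloride
Product: 3 3,5-bis(4-methoxybenzyloxy)benzyl alcohol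
Conditions: K2CO3, n-Bu4NI (cat.), DMF, 60 °C
Reagents that add atoms: 4-methoxybenzyl chloride, COc1ccc(CCl)cc1
Why: Williamson etherification, in which only the two phenols are deprotonated by carbonate, so the benzylic alcohol stays free.

Step 2
Reactants: 3 3,5-bis(4-methoxybenzyloxy)benzyl alcohol; 4 chlorotriisopropylsilane
Product: 5 triisopropyl[3,5-bis(4-methoxybenzyloxy)benzyloxy]silane
Conditions: imidazole, DMF, rt
Reagents that add atoms: chlorotriisopropylsilane, CC(C)[Si](Cl)(C(C)C)C(C)C
Why: Silylation of the primary alcohol; the bulky silyl ether is chosen because its oxygen is a poor partner for the carbene of step 7.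

Step 3
Reactants: 5 triisopropyl[3,5-bis(4-methoxybenzyloxy)benzyloxy]silane; 6 N-bromosuccinimide
Product: 7 [2-bromo-3,5-bis(4-methoxybenzyloxy)benzyloxy]triisopropylsilane
Conditions: MeCN, 0 °C
Reagents that add atoms: N-bromosuccinimide, O=C1CCC(=O)N1Br
Why: Electrophilic aromatic bromination, expected at the position ortho to the benzylic carbon and para to an alkoxy group (the usual site in 3,5-dialkoxybenzyl systems); the doubly alkoxy-activated central ring should react well before the anisyl rings.

Step 4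
Reactants: 7 [2-bromo-3,5-bis(4-methoxybenzyloxy)benzyloxy]triisopropylsilane; 8 3,5-dimethoxybenzaldehyde
Product: 10 racemic [2,4-bis(4-methoxybenzyloxy)-6-(triisopropylsilyloxymethyl)phenyl](3,5-dimethoxyphenyl)methanol, via aryllithium 9 (not isolated)
Conditions: n-BuLi, THF, −78 °C; then 8, −78 to 0 °C; aq. NH4Cl
Reagents that add atoms: 3,5-dimethoxybenzaldehyde, COc1cc(C=O)cc(OC)c1
Why: Bromine–lithium exchange followed by 1,2-addition to the aldehyde; the low temperature keeps the benzylic ethers from Wittig rearrangement, and the racemic carbinol centre is removed in step 5.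

Step 5
Reactants: 10 racemic diaryl carbinol
Product: 11 [2,4-bis(4-methoxybenzyloxy)-6-(triisopropylsilyloxymethyl)phenyl](3,5-dimethoxyphenyl)methanone
Conditions: Dess–Martin periodinane, CH2Cl2, rt
Reagents that add atoms: none
Why: Dess–Martin oxidation of a hindered diaryl carbinol; benzyl and silyl ethers are inert to it.

Step 6
Reactants: 11 diaryl ketone; 12 hydrazine (as hydrate)
Product: 13 hydrazone of 11 (E/Z mixture)
Conditions: N2H4·H2O (excess), AcOH (cat.), n-BuOH, 100 °C
Reagents that add atoms: hydrazine, NN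
Why: Hydrazone condensation, run with excess hydrazine under forcing conditions because the ketone is di-ortho-substituted; the excess also suppresses azine formation.

Step 7
Reactants: 13 hydrazone of 11
Product: 15 (2R,3S)-cis-3-(3,5-dimethoxyphenyl)-6-(4-methoxybenzyloxy)-2-(4-methoxyphenyl)-4-(triisopropylsilyloxymethyl)-2,3-dihydrobenzofuran, via diaryldiazomethane 14 (not isolated)
Conditions: MnO2, CH2Cl2, 0 °C, filtration; Rh2(S-PTAD)4 (1 mol %), CH2Cl2, 0 °C to rt
Reagents that add atoms: none
Why: Hydrazone oxidation to the diazo compound and dirhodium-catalysed intramolecular 1,5 C–H insertion of the donor/donor carbene into the benzylic C–H of the ortho 4-methoxybenzyl ether, closing dihydrofuran A; the chiral carboxylate ligands select the carbene face and the enantiotopic hydrogen, giving the cis ring and fixing C8a (C7a is corrected in step 12).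

Step 8
Reactants: 15 cis-dihydrobenzofuran silyl ether
Product: 16 (2R,3S)-cis-[3-(3,5-dimethoxyphenyl)-6-(4-methoxybenzyloxy)-2-(4-methoxyphenyl)-2,3-dihydrobenzofuran-4-yl]methanol
Conditions: n-Bu4NF, THF, 0 °C to rt
Reagents that add atoms: none
Why: Fluoride-mediated desilylation; nothing else in the molecule is fluoride-labile.

Step 9
Reactants: 16 benzylic alcohol
Product: 17 (2R,3S)-cis-3-(3,5-dimethoxyphenyl)-6-(4-methoxybenzyloxy)-2-(4-methoxyphenyl)-2,3-dihydrobenzofuran-4-carbaldehyde
Conditions: MnO2, CH2Cl2, rt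
Reagents that add atoms: none
Why: Selective MnO2 oxidation of a benzylic alcohol to the aldehyde without touching the dihydrobenzofuran.

Step 10
Reactants: 18 2,4-dimethoxybenzyl alcohol; 19 triethyl phosphite
Product: 21 diethyl (2,4-dimethoxybenzyl)phosphonate, via 2,4-dimethoxybenzyl chloride 20 (not isolated)
Conditions: SOCl2, CH2Cl2, 0 °C; evaporation; P(OEt)3, 120 °C
Reagents that add atoms: triethyl phosphite, CCOP(OCC)OCC
Why: Chlorination followed directly by a Michaelis–Arbuzov reaction, so the labile electron-rich benzyl chloride is never stored.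

Step 11
Reactants: 17 aldehyde; 21 diethyl (2,4-dimethoxybenzyl)phosphonate
Product: 23 (2R,3S)-cis-4-[(E)-2-(2,4-dimethoxyphenyl)ethenyl]-3-(3,5-dimethoxyphenyl)-6-(4-methoxybenzyloxy)-2-(4-methoxyphenyl)-2,3-dihydrobenzofuran, via sodium phosphonate carbanion 22 (not isolated)
Conditions: NaH, THF, 0 °C; then 17, 0 °C to rt
Reagents that add atoms: diethyl (2,4-dimethoxybenzyl)phosphonate, CCOP(=O)(Cc1ccc(OC)cc1OC)OCC
Why: Horner–Wadsworth–Emmons olefination, which should give the E-stilbene; the alkene geometry is lost again in step 12.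

Step 12
Reactants: 23 cis-dihydrobenzofuran stilbene
Product: 25 (7aS,8aS,7bS)-tetracyclic dimer phenol (O13b–H free; five methyl ethers), via cyclised cis ether 24 (not isolated)
Conditions: CF3CO2H, pentamethylbenzene, CH2Cl2, 0 °C to 40 °C
Reagents that add atoms: none
Why: Acid cascade copying the ε-viniferin to ampelopsin B conversion: protonation at C8b gives the 2,4-dimethoxybenzyl cation at C7b, which the resorcinol ring of unit A captures at C10a in a seven-membered Friedel–Crafts closure (7-endo with respect to the former C7b=C8b alkene) with the 2,4-dimethoxyphenyl group cis to H-8a (7bS, controlled by C8a); the same acid should cleave the remaining 4-methoxybenzyl ether (cation scavenged by pentamethylbenzene) and epimerise C7a to the trans ring through reversible C7a–O ionisation.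

Step 13
Reactants: 25 dimer phenol; 8 3,5-dimethoxybenzaldehyde
Product: 27 C14b-[hydroxy(3,5-dimethoxyphenyl)methyl] derivative of 25 (both carbinol epimers), via bromomagnesium phenoxide 26 (not isolated)
Conditions: EtMgBr, Et2O, 0 °C; toluene, 8, rt to 60 °C; aq. NH4Cl
Reagents that add atoms: 3,5-dimethoxybenzaldehyde, COc1cc(C=O)cc(OC)c1
Why: Ortho-specific hydroxyalkylation of a bromomagnesium phenoxide (aldehyde delivered within the magnesium chelate), so only the single free phenol ring reacts; attack is expected at C14b, para to O11b, and not at C12b between the two oxygens, as with orcinol-type phenols, and the new carbinol centre is erased in step 18.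

Step 14
Reactants: 27 ortho-hydroxybenzhydrol; 28 p-toluenesulfinic acid
Product: 29 C14b-[(3,5-dimethoxyphenyl)(p-tolylsulfonyl)methyl] derivative of 25 (both epimers at the sulfonyl carbon)
Conditions: CH2Cl2, rt
Reagents that add atoms: p-toluenesulfinic acid, Cc1ccc(S(=O)O)cc1
Why: Acid-promoted substitution of the ortho-hydroxybenzhydrol by sulfinate (S-alkylation through the benzhydryl cation), giving the bench-stable sulfone that is the standard base-triggered o-quinone methide precursor.

Step 15
Reactants: 30 (2S,5S)-hexane-2,5-diol; 31 methanesulfonyl chloride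
Product: 32 (2S,5S)-hexane-2,5-diyl dimethanesulfonate
Conditions: Et3N, CH2Cl2, 0 °C
Reagents that add atoms: methanesulfonyl chloride, CS(=O)(=O)Cl
Why: Mesylation of both secondary alcohols with retention at carbon.

Step 16
Reactants: 32 (2S,5S)-dimesylate; 33 sodium sulfide (as nonahydrate)
Product: 34 (2R,5R)-2,5-dimethylthiolane
Conditions: Na2S·9H2O, DMSO, 40 °C
Reagents that add atoms: sodium sulfide, [Na+].[Na+].[S-2]
Why: Double SN2 displacement by sulfide with inversion at both carbons, giving the twofold-symmetric trans-thiolane.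

Step 17
Reactants: 34 (2R,5R)-2,5-dimethylthiolane; 35 4-methoxybenzyl alcohol; 36 tetrafluoroboric acid (diethyl ether complex)
Product: 37 (2R,5R)-1-(4-methoxybenzyl)-2,5-dimethylthiolanium tetrafluoroborate
Conditions: HBF4·OEt2, CH2Cl2, 0 °C to rt
Reagents that add atoms: 4-methoxybenzyl alcohol, COc1ccc(CO)cc1; tetrafluoroboric acid, [H+].F[B-](F)(F)F
Why: S-alkylation of the sulfide by the 4-methoxybenzyl cation released from the alcohol by the strong acid; the twofold symmetry of the thiolane makes the two sulfur lone pairs equivalent, so a single salt forms.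

Step 18
Reactants: 29 sulfone; 37 (2R,5R)-thiolanium tetrafluoroborate
Product: 41 (7aS,8aS,7bS,7cR,8cR)-octamethyl ether of the target, via o-quinone methide 38 (not isolated), via sulfonium ylide 39 (not isolated), via betaine 40 (not isolated)
Conditions: KN(SiMe3)2, THF, −78 °C (phenoxide of 29 and ylide 39 formed in separate flasks, one equivalent of base per acidic site, then combined); −78 to 0 °C
Reagents that add atoms: (2R,5R)-1-(4-methoxybenzyl)-2,5-dimethylthiolanium tetrafluoroborate, C[C@@H]1CC[C@@H](C)[S+]1Cc1ccc(OC)cc1.F[B-](F)(F)F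
Why: Proposed new method: the phenoxide of 29 expels p-toluenesulfinate (E1cB) to release o-quinone methide 38, the semi-stabilised benzylide 39 adds through its carbanion to C8c with re-aromatisation of the central ring of unit B to betaine 40, and the phenoxide O13b then displaces the thiolane at C7c. The closest known reaction type is the [4+1] annulation of o-quinone methides from 2-(sulfonylalkyl)phenols with carbonyl-stabilised sulfonium ylides to trans-2,3-dihydrobenzofurans, combined with the asymmetric epoxidation and cyclopropanation chemistry of twofold-symmetric thiolanium benzylides; what is new is a chiral semi-stabilised benzylide on an o-quinone methide. Dihydrofuran C closes by 5-exo-tet O-alkylation (SN2 with inversion at C7c) after the intermolecular C8c–C7c bond formation. C8c is set in the addition step by reagent control: the (2R,5R)-thiolanium group exposes one face of the ylide carbon, which adds anti (aryl groups apart) to one face of the planar o-quinone methide, the stereocentres of 29 being remote. C7c follows from the ylide face and the invertive closure, which gives the 7c,8c-trans ring. The step needs a single o-quinone methide geometry and clean conjugate addition: the peri C8b methylene forces the 3,5-dimethoxyphenyl group to the carbonyl side, the methide is the only electrophile present, and because 29 is enantiopure any wrong-sense adduct is a diastereomer removable by chromatography.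

Step 19
Reactants: 41 octamethyl ether
Product: 42 target CNP0154047.3
Conditions: BBr3, CH2Cl2, −78 °C to rt; then H2O
Reagents that add atoms: none
Why: Lewis-acid cleavage of the eight aryl methyl ethers with BBr3; the trans-dihydrobenzofurans are the thermodynamic isomers and C8a, C7b and C8c carry no ionisable bond, so the configuration should be retained.

**Compound list**

1 | 3,5-dihydroxybenzyl alcohol | OCc1cc(O)cc(O)c1 | starting material
2 | 4-methoxybenzyl chloride | COc1ccc(CCl)cc1 | starting material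
3 | 3,5-bis(4-methoxybenzyloxy)benzyl alcohol | COc1ccc(COc2cc(CO)cc(OCc3ccc(OC)cc3)c2)cc1 | intermediate
4 | chlorotriisopropylsilane | CC(C)[Si](Cl)(C(C)C)C(C)C | starting material
5 | triisopropyl[3,5-bis(4-methoxybenzyloxy)benzyloxy]silane | COc1ccc(COc2cc(CO[Si](C(C)C)(C(C)C)C(C)C)cc(OCc3ccc(OC)cc3)c2)cc1 | intermediate
6 | N-bromosuccinimide | O=C1CCC(=O)N1Br | starting material
7 | [2-bromo-3,5-bis(4-methoxybenzyloxy)benzyloxy]triisopropylsilane | COc1ccc(COc2cc(OCc3ccc(OC)cc3)cc(CO[Si](C(C)C)(C(C)C)C(C)C)c2Br)cc1 | intermediate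
8 | 3,5-dimethoxybenzaldehyde | COc1cc(C=O)cc(OC)c1 | starting material
9 | aryllithium from 7 | COc1ccc(COc2cc(OCc3ccc(OC)cc3)cc(CO[Si](C(C)C)(C(C)C)C(C)C)c2[Li])cc1 | intermediate
10 | racemic [2,4-bis(4-methoxybenzyloxy)-6-(triisopropylsilyloxymethyl)phenyl](3,5-dimethoxyphenyl)methanol | COc1ccc(COc2cc(OCc3ccc(OC)cc3)cc(CO[Si](C(C)C)(C(C)C)C(C)C)c2C(O)c2cc(OC)cc(OC)c2)cc1 | intermediate
11 | [2,4-bis(4-methoxybenzyloxy)-6-(triisopropylsilyloxymethyl)phenyl](3,5-dimethoxyphenyl)methanone | COc1ccc(COc2cc(OCc3ccc(OC)cc3)cc(CO[Si](C(C)C)(C(C)C)C(C)C)c2C(=O)c2cc(OC)cc(OC)c2)cc1 | intermediate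
12 | hydrazine | NN | starting material
13 | hydrazone of 11 | COc1ccc(COc2cc(OCc3ccc(OC)cc3)cc(CO[Si](C(C)C)(C(C)C)C(C)C)c2C(=NN)c2cc(OC)cc(OC)c2)cc1 | intermediate
14 | diaryldiazomethane from 13 | COc1ccc(COc2cc(OCc3ccc(OC)cc3)cc(CO[Si](C(C)C)(C(C)C)C(C)C)c2C(=[N+]=[N-])c2cc(OC)cc(OC)c2)cc1 | intermediate
15 | (2R,3S)-cis-3-(3,5-dimethoxyphenyl)-6-(4-methoxybenzyloxy)-2-(4-methoxyphenyl)-4-(triisopropylsilyloxymethyl)-2,3-dihydrobenzofuran | COc1ccc([C@@H]2Oc3cc(OCc4ccc(OC)cc4)cc(CO[Si](C(C)C)(C(C)C)C(C)C)c3[C@@H]2c2cc(OC)cc(OC)c2)cc1 | intermediate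
16 | (2R,3S)-cis-[3-(3,5-dimethoxyphenyl)-6-(4-methoxybenzyloxy)-2-(4-methoxyphenyl)-2,3-dihydrobenzofuran-4-yl]methanol | COc1ccc([C@@H]2Oc3cc(OCc4ccc(OC)cc4)cc(CO)c3[C@@H]2c2cc(OC)cc(OC)c2)cc1 | intermediate
17 | (2R,3S)-cis-3-(3,5-dimethoxyphenyl)-6-(4-methoxybenzyloxy)-2-(4-methoxyphenyl)-2,3-dihydrobenzofuran-4-carbaldehyde | COc1ccc([C@@H]2Oc3cc(OCc4ccc(OC)cc4)cc(C=O)c3[C@@H]2c2cc(OC)cc(OC)c2)cc1 | intermediate
18 | 2,4-dimethoxybenzyl alcohol | COc1ccc(CO)c(OC)c1 | starting material
19 | triethyl phosphite | CCOP(OCC)OCC | starting material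
20 | 2,4-dimethoxybenzyl chloride | COc1ccc(CCl)c(OC)c1 | intermediate
21 | diethyl (2,4-dimethoxybenzyl)phosphonate | CCOP(=O)(Cc1ccc(OC)cc1OC)OCC | intermediate
22 | sodium salt of the carbanion of 21 | [Na+].CCOP(=O)([CH-]c1ccc(OC)cc1OC)OCC | intermediate
23 | (2R,3S)-cis-4-[(E)-2-(2,4-dimethoxyphenyl)ethenyl]-3-(3,5-dimethoxyphenyl)-6-(4-methoxybenzyloxy)-2-(4-methoxyphenyl)-2,3-dihydrobenzofuran | COc1ccc([C@@H]2Oc3cc(OCc4ccc(OC)cc4)cc(/C=C/c4ccc(OC)cc4OC)c3[C@@H]2c2cc(OC)cc(OC)c2)cc1 | intermediate
24 | seven-membered-ring-closed tetracycle still carrying the cis dihydrofuran A and the O13b 4-methoxybenzyl ether (7aR,8aS,7bS) | COc1ccc([C@@H]2Oc3cc(OCc4ccc(OC)cc4)cc4c3[C@@H]2c2cc(OC)cc(OC)c2[C@H](c2ccc(OC)cc2OC)C4)cc1 | intermediate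
25 | (7aS,8aS,7bS)-tetracyclic dimer phenol with free O13b–H, trans dihydrofuran A and five methyl ethers | COc1ccc([C@H]2Oc3cc(O)cc4c3[C@@H]2c2cc(OC)cc(OC)c2[C@H](c2ccc(OC)cc2OC)C4)cc1 | intermediate
26 | bromomagnesium phenoxide of 25 | COc1ccc([C@H]2Oc3cc(O[Mg]Br)cc4c3[C@@H]2c2cc(OC)cc(OC)c2[C@H](c2ccc(OC)cc2OC)C4)cc1 | intermediate
27 | C14b-[hydroxy(3,5-dimethoxyphenyl)methyl] derivative of 25, both carbinol epimers | COc1ccc([C@H]2Oc3cc(O)c(C(O)c4cc(OC)cc(OC)c4)c4c3[C@@H]2c2cc(OC)cc(OC)c2[C@H](c2ccc(OC)cc2OC)C4)cc1 | intermediate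
28 | p-toluenesulfinic acid | Cc1ccc(S(=O)O)cc1 | starting material
29 | C14b-[(3,5-dimethoxyphenyl)(p-tolylsulfonyl)methyl] derivative of 25, both epimers at the sulfonyl carbon | COc1ccc([C@H]2Oc3cc(O)c(C(c4cc(OC)cc(OC)c4)S(=O)(=O)c4ccc(C)cc4)c4c3[C@@H]2c2cc(OC)cc(OC)c2[C@H](c2ccc(OC)cc2OC)C4)cc1 | intermediate
30 | (2S,5S)-hexane-2,5-diol | C[C@H](O)CC[C@H](C)O | starting material
31 | methanesulfonyl chloride | CS(=O)(=O)Cl | starting material
32 | (2S,5S)-hexane-2,5-diyl dimethanesulfonate | C[C@H](OS(C)(=O)=O)CC[C@H](C)OS(C)(=O)=O | intermediate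
33 | sodium sulfide | [Na+].[Na+].[S-2] | starting material
34 | (2R,5R)-2,5-dimethylthiolane | C[C@@H]1CC[C@@H](C)S1 | intermediate
35 | 4-methoxybenzyl alcohol | COc1ccc(CO)cc1 | starting material
36 | tetrafluoroboric acid | [H+].F[B-](F)(F)F | starting material
37 | (2R,5R)-1-(4-methoxybenzyl)-2,5-dimethylthiolanium tetrafluoroborate | C[C@@H]1CC[C@@H](C)[S+]1Cc1ccc(OC)cc1.F[B-](F)(F)F | intermediate
38 | o-quinone methide of the dimer (C13b=O, C14b=C8c, the 3,5-dimethoxyphenyl group on the carbonyl side) | COc1ccc([C@H]2OC3=CC(=O)\C(=C/c4cc(OC)cc(OC)c4)C4=C3[C@@H]2c2cc(OC)cc(OC)c2[C@H](c2ccc(OC)cc2OC)C4)cc1 | intermediate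
39 | (2R,5R)-2,5-dimethylthiolanium 4-methoxybenzylide | C[C@@H]1CC[C@@H](C)[S+]1[CH-]c1ccc(OC)cc1 | intermediate
40 | betaine: O13b phenoxide whose C14b–C8c–C7c chain carries the 3,5-dimethoxyphenyl group at C8c and the 4-methoxyphenyl and thiolanium groups at C7c | COc1ccc([C@H]2Oc3cc([O-])c([C@@H](c4cc(OC)cc(OC)c4)[C@@H](c4ccc(OC)cc4)[S+]4[C@H](C)CC[C@H]4C)c4c3[C@@H]2c2cc(OC)cc(OC)c2[C@H](c2ccc(OC)cc2OC)C4)cc1 | intermediate
41 | octamethyl ether of the target (7aS,8aS,7bS,7cR,8cR) | COc1ccc([C@H]2Oc3cc4c(c5c3[C@@H]2c2cc(OC)cc(OC)c2[C@H](c2ccc(OC)cc2OC)C5)[C@@H](c2cc(OC)cc(OC)c2)[C@H](c2ccc(OC)cc2)O4)cc1 | intermediate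
42 | CNP0154047.3 | Oc1ccc([C@H]2Oc3cc4c(c5c3[C@@H]2c2cc(O)cc(O)c2[C@H](c2ccc(O)cc2O)C5)[C@@H](c2cc(O)cc(O)c2)[C@H](c2ccc(O)cc2)O4)cc1 | target

**Step count**

Total: 19 steps. Longest linear sequence: 15 steps (1–9, 11–14, 18, 19). Steps 10 and 15–17 are side branches.

**Steps most likely to fail, with fallbacks**

1. Step 18. The facial discrimination by the chiral ylide may be weak on so reactive an acceptor, the ylide may decompose before the o-quinone methide is released, or the methide may dimerise. The fallback uses the known carbene route already used for dihydrofuran A and sets out from 27. Selective O-alkylation of the phenol with 4-methoxybenzyl chloride (K2CO3, DMF) should give the 4-methoxybenzyl ether F1. Dess–Martin oxidation then gives the diaryl ketone F2, and hydrazine gives the hydrazone F3. MnO2 oxidation to the diaryldiazomethane F4 and insertion with the mirror-image catalyst Rh2(R-PTAD)4 should give the (7cS,8cR)-cis-dihydrobenzofuran F5. Treatment of F5 with CF3CO2H in CH2Cl2 epimerises C7c, and the sequence comes back to the route at 41.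

2. Step 7. The di-ortho-substituted diaryl carbene may be diverted (azine formation, attack on the silyl ether oxygen) or may insert with eroded enantioselection, and the hydrazone before it may form sluggishly. The fallback replaces the carbene by an anionic ring closure and a resolution, and sets out from 11. LDA (THF, −78 to 0 °C) deprotonates the ortho benzylic ether, and intramolecular addition to the ketone gives the 3-hydroxy-2,3-diaryl-2,3-dihydrobenzofuran F6. Ionic hydrogenation (Et3SiH, CF3CO2H, CH2Cl2) reduces the C8a cation and removes the second 4-methoxybenzyl ether, giving the racemic trans phenol F7. F7 is resolved by preparative chromatography on a chiral stationary phase, and the (2S,3S) enantiomer is kept. n-Bu4NF gives the diol F8, MnO2 the aldehyde F9, and olefination with 21 (one extra equivalent of NaH for the phenol) the stilbene F10. CF3CO2H then closes the seven-membered ring, and the sequence comes back to the route at 25.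

3. Step 13. Carbon–carbon bond formation at C14b, flanked by the phenoxide and the C8b methylene, may be slow with the bulky aromatic aldehyde, or may leak to C12b. The fallback splits the event into a small electrophile and an aryl nucleophile and sets out from 25. Magnesium-mediated ortho-formylation (MgCl2, Et3N, paraformaldehyde, MeCN, reflux) gives the salicylaldehyde F11. Addition of 3,5-dimethoxyphenylmagnesium bromide (two equivalents, the first consumed by the phenol) comes back to the route at 27.

**Further compounds**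

F1 | step 18 | O13b 4-methoxybenzyl ether of 27 | COc1ccc([C@H]2Oc3cc(OCc4ccc(OC)cc4)c(C(O)c4cc(OC)cc(OC)c4)c4c3[C@@H]2c2cc(OC)cc(OC)c2[C@H](c2ccc(OC)cc2OC)C4)cc1
F2 | step 18 | C14b 3,5-dimethoxybenzoyl ketone from F1 | COc1ccc([C@H]2Oc3cc(OCc4ccc(OC)cc4)c(C(=O)c4cc(OC)cc(OC)c4)c4c3[C@@H]2c2cc(OC)cc(OC)c2[C@H](c2ccc(OC)cc2OC)C4)cc1
F3 | step 18 | hydrazone of F2 | COc1ccc([C@H]2Oc3cc(OCc4ccc(OC)cc4)c(C(=NN)c4cc(OC)cc(OC)c4)c4c3[C@@H]2c2cc(OC)cc(OC)c2[C@H](c2ccc(OC)cc2OC)C4)cc1
F4 | step 18 | diaryldiazomethane from F3 | COc1ccc([C@H]2Oc3cc(OCc4ccc(OC)cc4)c(C(=[N+]=[N-])c4cc(OC)cc(OC)c4)c4c3[C@@H]2c2cc(OC)cc(OC)c2[C@H](c2ccc(OC)cc2OC)C4)cc1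
F5 | step 18 | (7cS,8cR)-cis epimer of 41 | COc1ccc([C@H]2Oc3cc4c(c5c3[C@@H]2c2cc(OC)cc(OC)c2[C@H](c2ccc(OC)cc2OC)C5)[C@@H](c2cc(OC)cc(OC)c2)[C@@H](c2ccc(OC)cc2)O4)cc1
F6 | step 7 | 3-(3,5-dimethoxyphenyl)-3-hydroxy-6-(4-methoxybenzyloxy)-2-(4-methoxyphenyl)-4-(triisopropylsilyloxymethyl)-2,3-dihydrobenzofuran (racemic, diastereomer mixture) | COc1ccc(C2Oc3cc(OCc4ccc(OC)cc4)cc(CO[Si](C(C)C)(C(C)C)C(C)C)c3C2(O)c2cc(OC)cc(OC)c2)cc1
F7 | step 7 | trans-3-(3,5-dimethoxyphenyl)-2-(4-methoxyphenyl)-4-(triisopropylsilyloxymethyl)-2,3-dihydrobenzofuran-6-ol, formed as the racemate, drawn as the (2S,3S) enantiomer kept after resolution | COc1ccc([C@H]2Oc3cc(O)cc(CO[Si](C(C)C)(C(C)C)C(C)C)c3[C@@H]2c2cc(OC)cc(OC)c2)cc1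
F8 | step 7 | (2S,3S)-trans-3-(3,5-dimethoxyphenyl)-4-(hydroxymethyl)-2-(4-methoxyphenyl)-2,3-dihydrobenzofuran-6-ol | COc1ccc([C@H]2Oc3cc(O)cc(CO)c3[C@@H]2c2cc(OC)cc(OC)c2)cc1
F9 | step 7 | (2S,3S)-trans-3-(3,5-dimethoxyphenyl)-6-hydroxy-2-(4-methoxyphenyl)-2,3-dihydrobenzofuran-4-carbaldehyde | COc1ccc([C@H]2Oc3cc(O)cc(C=O)c3[C@@H]2c2cc(OC)cc(OC)c2)cc1
F10 | step 7 | (2S,3S)-trans-4-[(E)-2-(2,4-dimethoxyphenyl)ethenyl]-3-(3,5-dimethoxyphenyl)-2-(4-methoxyphenyl)-2,3-dihydrobenzofuran-6-ol | COc1ccc([C@H]2Oc3cc(O)cc(/C=C/c4ccc(OC)cc4OC)c3[C@@H]2c2cc(OC)cc(OC)c2)cc1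
F11 | step 13 | C14b-formyl derivative of 25 (salicylaldehyde) | COc1ccc([C@H]2Oc3cc(O)c(C=O)c4c3[C@@H]2c2cc(OC)cc(OC)c2[C@H](c2ccc(OC)cc2OC)C4)cc1
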